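**Retrosynthetic overview**
1. In ent-kaurane numbering (ring A = cyclohexane; rings C and D = the six- and five-membered rings of the bicyclo[3.2.1]octane), the target comes from its bis[2-(trimethylsilyl)ethyl] ester 24 by fluoride cleavage. Ester 24 is cut at C13–C14 (ring C) and C8–C15 (ring D) in one operation, back to the acyclic keto-enal 21.
2. Enabling feature: in ring D, C16 (carrying the exocyclic CH2, C17) with C15 and C13 is a trimethylenemethane unit, and C13 is also alpha to the ring C ketone C12; C14 and C8 are the beta and alpha carbons of the C7 aldehyde. Ring D is thus the (3+2) adduct of an acyl-stabilised trimethylenemethane–palladium dipole and a 2-substituted acrolein, and the C9–C11–C12 tether makes the same event close ring C.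
3. Keto-enal 21 comes from ring A alkene 10, (5R)-5-menthyloxybutenolide 11 and allyl chloride 17. An iron-hydride radical conjugate addition forms C9–C10 and sets both centres; the lactone carbonyl becomes the C12 ketone and the acetal carbon becomes C8.
4. Alkene 10 comes from an enantioselective Diels–Alder reaction of silyloxydiene 2 with fumarate 5, methylation at C4, and conversion of the ketone into the ring alkene.
5. Order of ring formation: ring A (step 3), then rings C and D together (step 13).

Key step: step 13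

**Remarks (assumptions on the chemistry)**
- The (S)-configured oxazaborolidinium catalyst is assumed to give the (1S,2S) adduct 6; if the sense of induction is the opposite, the equally available (R)-catalyst is used and nothing else changes.
- The methyl-bearing ring carbon of 6, 7 and 8 and the enol ether geometry of 14 and 19 are carried as mixtures; both elements are erased later (steps 5 and 12).

Step 1
Reactants: 1 pent-1-en-3-one
Product: 2 (Z)-triisopropyl(penta-1,3-dien-3-yloxy)silane
Conditions: i-Pr3SiOTf (1.1 equiv), Et3N (1.5 equiv), CH2Cl2, 0 °C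
Reagents that add atoms: triisopropylsilyl trifluoromethanesulfonate, CC(C)[Si](OS(=O)(=O)C(F)(F)F)(C(C)C)C(C)C
Why: Soft enolisation of the ethyl ketone (silyl enol ether formation) can only occur towards the ethyl group and should give the Z enol ether, the reactive geometry of this 2-silyloxy diene; no stereocentre is formed.

Step 2
Reactants: 3 fumaryl chloride; 4 2-(trimethylsilyl)ethanol
Product: 5 bis[2-(trimethylsilyl)ethyl] fumarate
Conditions: 4 (2.2 equiv in all), pyridine (2.4 equiv), DMAP (5 mol%), CH2Cl2, 0 °C to rt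
Reagents that add atoms: second equivalent of 2-(trimethylsilyl)ethanol 4, C[Si](C)(C)CCO
Why: Twofold esterification of the diacid chloride, one molecule of the alcohol per acyl chloride group, keeps the E alkene and installs ester groups that fluoride can remove at the end without access to the hindered carbonyls; no stereocentre is formed.

Step 3
Reactants: 2 (Z)-triisopropyl(penta-1,3-dien-3-yloxy)silane; 5 bis[2-(trimethylsilyl)ethyl] fumarate
Product: 6 bis[2-(trimethylsilyl)ethyl] (1S,2S)-3-methyl-4-[(triisopropylsilyl)oxy]cyclohex-4-ene-1,2-dicarboxylate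
Conditions: (S)-3,3-diphenyl-1-(o-tolyl)tetrahydro-1H,3H-pyrrolo[1,2-c][1,3,2]oxazaborole (20 mol%), HNTf2 (20 mol%), CH2Cl2, −40 to −20 °C
Reagents that add atoms: none
Why: Enantioselective Diels–Alder reaction in which the chiral oxazaborolidinium ion binds one ester carbonyl of the C2-symmetric fumarate and shields one face, so the electron-rich diene sets the two ester-bearing carbons trans (from the E dienophile) with the absolute sense fixed by the catalyst, the symmetric dienophile removing any regiochemical question.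

Step 4
Reactants: 6 bis[2-(trimethylsilyl)ethyl] (1S,2S)-3-methyl-4-[(triisopropylsilyl)oxy]cyclohex-4-ene-1,2-dicarboxylate
Product: 8 bis[2-(trimethylsilyl)ethyl] (1R,2S)-1,3-dimethyl-4-oxocyclohexane-1,2-dicarboxylate, via methylated silyl enol ether 7 (not isolated)
Conditions: LiN(i-Pr)2 (1.1 equiv), THF, −78 °C; MeI, −78 to −20 °C; then 2 M HCl, THF, rt
Reagents that add atoms: iodomethane, CI
Why: Kinetic ester enolate alkylation in which the base should remove the less hindered alpha-hydrogen (the one not flanked by the methyl-bearing carbon) and iodomethane should attack the face opposite the neighbouring ester, held pseudoaxial by allylic 1,3-strain, making the quaternary carbon R with the two esters cis, after which acid hydrolyses the silyl enol ether.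

Step 5
Reactants: 8 bis[2-(trimethylsilyl)ethyl] (1R,2S)-1,3-dimethyl-4-oxocyclohexane-1,2-dicarboxylate
Product: 9 bis[2-(trimethylsilyl)ethyl] (1R,2S)-1,3-dimethyl-4-{[(trifluoromethyl)sulfonyl]oxy}cyclohex-3-ene-1,2-dicarboxylate
Conditions: Tf2O (1.3 equiv), 2,6-di-tert-butyl-4-methylpyridine (1.5 equiv), CH2Cl2, 0 °C to rt
Reagents that add atoms: trifluoromethanesulfonic anhydride, O=S(=O)(OS(=O)(=O)C(F)(F)F)C(F)(F)F
Why: Enol triflate formation with triflic anhydride and a hindered pyridine should favour the more substituted enol triflate, which also erases the epimeric methyl-bearing centre; no new stereocentre is formed.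

Step 6
Reactants: 9 bis[2-(trimethylsilyl)ethyl] (1R,2S)-1,3-dimethyl-4-{[(trifluoromethyl)sulfonyl]oxy}cyclohex-3-ene-1,2-dicarboxylate
Product: 10 bis[2-(trimethylsilyl)ethyl] (1R,2S)-1,3-dimethylcyclohex-3-ene-1,2-dicarboxylate
Conditions: Pd(OAc)2 (5 mol%), PPh3 (10 mol%), HCO2H (2 equiv), Bu3N (3 equiv), DMF, 60 °C
Reagents that add atoms: none
Why: Palladium-catalysed formate reduction of the vinyl triflate (oxidative addition, decarboxylation of formate to a palladium hydride, reductive elimination) should give the trisubstituted ring alkene at the position of the triflate; no new stereocentre is formed.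

Step 7
Reactants: 10 bis[2-(trimethylsilyl)ethyl] (1R,2S)-1,3-dimethylcyclohex-3-ene-1,2-dicarboxylate; 11 (5R)-5-{[(1R,2S,5R)-5-methyl-2-(propan-2-yl)cyclohexyl]oxy}furan-2(5H)-one
Product: 12 bis[2-(trimethylsilyl)ethyl] (1R,2S,3S)-1,3-dimethyl-3-[(2R,3S)-2-{[(1R,2S,5R)-5-methyl-2-(propan-2-yl)cyclohexyl]oxy}-5-oxooxolan-3-yl]cyclohexane-1,2-dicarboxylate
Conditions: Fe(acac)3 (30 mol%), PhSiH3 (2.5 equiv), 11 (3 equiv), EtOH/ethylene glycol, 60 °C
Reagents that add atoms: none
Why: Iron-hydride hydrogen-atom transfer to the trisubstituted alkene gives the tertiary ring A radical, which should undergo Giese addition to the beta-carbon of the butenolide anti to the menthyloxy group (side-chain methine S) and on the ring face opposite the vicinal ester and the axial ester of the neighbouring quaternary carbon (new quaternary carbon S).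

Step 8
Reactants: 12 bis[2-(trimethylsilyl)ethyl] (1R,2S,3S)-1,3-dimethyl-3-[(2R,3S)-2-{[(1R,2S,5R)-5-methyl-2-(propan-2-yl)cyclohexyl]oxy}-5-oxooxolan-3-yl]cyclohexane-1,2-dicarboxylate
Product: 13 bis[2-(trimethylsilyl)ethyl] (1R,2S,3S)-3-{(2S)-4-[methoxy(methyl)amino]-1,4-dioxobutan-2-yl}-1,3-dimethylcyclohexane-1,2-dicarboxylate
Conditions: MeNH(OMe)·HCl (3 equiv), AlMe3 (3 equiv), CH2Cl2, 0 °C to rt; aq. KNaC4H4O6 work-up
Reagents that add atoms: N,O-dimethylhydroxylamine hydrochloride, CNOC.Cl
Why: Aminolysis of the unhindered acylal-type lactone by the aluminium amide should open the ring to the N-methoxy-N-methylamide while the released hemiacetal collapses to the aldehyde with loss of menthol, the two hindered ring A esters and all stereocentres staying untouched.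

Step 9
Reactants: 13 bis[2-(trimethylsilyl)ethyl] (1R,2S,3S)-3-{(2S)-4-[methoxy(methyl)amino]-1,4-dioxobutan-2-yl}-1,3-dimethylcyclohexane-1,2-dicarboxylate
Product: 14 bis[2-(trimethylsilyl)ethyl] (1R,2S,3S)-3-{(3R)-1-methoxy-5-[methoxy(methyl)amino]-5-oxopent-1-en-3-yl}-1,3-dimethylcyclohexane-1,2-dicarboxylate
Conditions: Ph3P(CH2OMe)Cl (2.5 equiv), KN(SiMe3)2 (2.4 equiv), THF, −78 to 0 °C
Reagents that add atoms: (methoxymethyl)triphenylphosphonium chloride, COC[P+](c1ccccc1)(c1ccccc1)c1ccccc1.[Cl-]
Why: Wittig methoxymethylenation with the small non-stabilised ylide at low temperature should convert the hindered aldehyde into the enol ether (E/Z mixture) before its alpha-methine can epimerise, the amide being inert to the ylide; no new stereocentre is formed.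

Step 10
Reactants: 15 3-chloro-2-(chloromethyl)prop-1-ene; 16 phenol
Product: 17 {[2-(chloromethyl)prop-2-en-1-yl]oxy}benzene
Conditions: K2CO3, acetone, reflux, 15 in threefold excess
Reagents that add atoms: none
Why: Williamson ether synthesis with the bis-allylic dichloride in excess should stop at the mono-ether; no stereocentre is formed.

Step 11
Reactants: 14 bis[2-(trimethylsilyl)ethyl] (1R,2S,3S)-3-{(3R)-1-methoxy-5-[methoxy(methyl)amino]-5-oxopent-1-en-3-yl}-1,3-dimethylcyclohexane-1,2-dicarboxylate; 17 {[2-(chloromethyl)prop-2-en-1-yl]oxy}benzene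
Product: 19 bis[2-(trimethylsilyl)ethyl] (1R,2S,3S)-3-[(3R)-1-methoxy-5-oxo-7-(phenoxymethyl)octa-1,7-dien-3-yl]-1,3-dimethylcyclohexane-1,2-dicarboxylate, via allylmagnesium chloride 18 (not isolated)
Conditions: 17, Mg turnings, THF, 0 °C; then 14, THF, −78 °C; aq. NH4Cl
Reagents that add atoms: none
Why: The allylic Grignard reagent should add once to the N-methoxy-N-methylamide because the magnesium chelate of the tetrahedral adduct survives until work-up (ketone synthesis from an N-methoxy-N-methylamide), giving the beta,gamma-unsaturated ketone with the allylic phenyl ether in place; no new stereocentre is formed.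

Step 12
Reactants: 19 bis[2-(trimethylsilyl)ethyl] (1R,2S,3S)-3-[(3R)-1-methoxy-5-oxo-7-(phenoxymethyl)octa-1,7-dien-3-yl]-1,3-dimethylcyclohexane-1,2-dicarboxylate
Product: 21 bis[2-(trimethylsilyl)ethyl] (1R,2S,3S)-3-[(3S)-2-formyl-5-oxo-7-(phenoxymethyl)octa-1,7-dien-3-yl]-1,3-dimethylcyclohexane-1,2-dicarboxylate, via Mannich base 20 (not isolated)
Conditions: CH2=NMe2 I (1.5 equiv), CH2Cl2, 0 °C to rt; then sat. aq. NaHCO3, THF, 40 °C
Reagents that add atoms: N,N-dimethylmethyleneiminium iodide, C=[N+](C)C.[I-]; water, O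
Why: Mannich reaction of the electron-rich enol ether with the iminium salt puts the aminomethyl group on the carbon next to the side-chain methine, hydrolysis of the oxocarbenium ion gives the beta-amino aldehyde and mild base eliminates dimethylamine to the 2-substituted acrolein, so that a saturated aldehyde is never held beside the ketone; the transient centre is lost again.

Step 13
Reactants: 21 bis[2-(trimethylsilyl)ethyl] (1R,2S,3S)-3-[(3S)-2-formyl-5-oxo-7-(phenoxymethyl)octa-1,7-dien-3-yl]-1,3-dimethylcyclohexane-1,2-dicarboxylate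
Product: 24 bis[2-(trimethylsilyl)ethyl] (1R,2S,3S)-3-[(1R,2S,5R)-1-formyl-6-methylidene-4-oxobicyclo[3.2.1]octan-2-yl]-1,3-dimethylcyclohexane-1,2-dicarboxylate, via palladium zwitterion 22 (not isolated), via Michael adduct 23 (not isolated)
Conditions: Pd2(dba)3·CHCl3 (5 mol%), dppe (12 mol%), THF (0.01 M), 65 °C
Reagents that add atoms: none
Why: Proposed new method: zerovalent palladium ionises the allylic phenyl ether and the released phenoxide removes the hydrogen that lies between the ketone and the cationic allyl unit, giving the acyl-stabilised trimethylenemethane–palladium zwitterion 22, whose carbanionic carbon adds 1,4 to the tethered 2-substituted acrolein (23) before the aldehyde enolate alkylates an allyl terminus. The closest known reactions are the intermolecular (3+2) cycloadditions of 2-(cyanomethyl)allyl and 2-(sulfonylmethyl)allyl carbonates and of acyl-substituted trimethylenemethane–palladium species with Michael acceptors, and the fused-mode intramolecular trimethylenemethane cycloaddition; the bridging mode with a ketone-stabilised dipole and an enal is not known. Ring C closes first by a 6-(enolendo)-endo-trig Michael addition (C13 to C14), and ring D second by a 5-exo attack of the enolate carbon C8 on the allyl terminus C15, anti to palladium. The quaternary carbon C8 is controlled by the existing C9 centre: allylic 1,3-strain in the exocyclic aldehyde enolate of 23 should force the bulky ring A substituent axial, so the allyl unit reaches C8 from the opposite axial face; C13 stays epimerisable next to the ketone until ring closure, and only the epimer with an axial allyl group can bridge. The step needs 1,4- and not 1,2-addition to the enal and C- and not O-allylation; the competing aldol addition and O-allylations are reversible under zerovalent palladium while the C–C ring closure is not, and the two allyl termini are equivalent, so no regiochemical issue arises there. High dilution is chosen to suppress oligomerisation.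

Step 14
Reactants: 24 bis[2-(trimethylsilyl)ethyl] (1R,2S,3S)-3-[(1R,2S,5R)-1-formyl-6-methylidene-4-oxobicyclo[3.2.1]octan-2-yl]-1,3-dimethylcyclohexane-1,2-dicarboxylate
Product: 25 (1R,2S,3S)-3-[(1R,2S,5R)-1-formyl-6-methylidene-4-oxobicyclo[3.2.1]octan-2-yl]-1,3-dimethylcyclohexane-1,2-dicarboxylic acid (CNP0320711.1)
Conditions: Bu4NF (5 equiv), THF, 0 °C to rt; then 1 M HCl to pH 3
Reagents that add atoms: none
Why: Fluoride-induced fragmentation of the two 2-(trimethylsilyl)ethyl esters (attack at silicon, loss of ethene) does not depend on access to the hindered carbonyl groups and should leave the non-enolisable aldehyde, the ketone, the exocyclic alkene and all stereocentres alone.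

**Compound list**
1 | pent-1-en-3-one | C=CC(=O)CC | starting material
2 | (Z)-triisopropyl(penta-1,3-dien-3-yloxy)silane | C=C/C(O[Si](C(C)C)(C(C)C)C(C)C)=C/C | intermediate
3 | fumaryl chloride | O=C(Cl)/C=C/C(=O)Cl | starting material
4 | 2-(trimethylsilyl)ethanol | C[Si](C)(C)CCO | starting material
5 | bis[2-(trimethylsilyl)ethyl] fumarate | C[Si](C)(C)CCOC(=O)/C=C/C(=O)OCC[Si](C)(C)C | intermediate
6 | bis[2-(trimethylsilyl)ethyl] (1S,2S)-3-methyl-4-[(triisopropylsilyl)oxy]cyclohex-4-ene-1,2-dicarboxylate (trans diester, C3 epimers) | CC1C(O[Si](C(C)C)(C(C)C)C(C)C)=CC[C@H](C(=O)OCC[Si](C)(C)C)[C@H]1C(=O)OCC[Si](C)(C)C | intermediate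
7 | bis[2-(trimethylsilyl)ethyl] (1R,2S)-1,3-dimethyl-4-[(triisopropylsilyl)oxy]cyclohex-4-ene-1,2-dicarboxylate (cis diester, C3 epimers; not isolated) | CC1C(O[Si](C(C)C)(C(C)C)C(C)C)=CC[C@@](C)(C(=O)OCC[Si](C)(C)C)[C@H]1C(=O)OCC[Si](C)(C)C | intermediate
8 | bis[2-(trimethylsilyl)ethyl] (1R,2S)-1,3-dimethyl-4-oxocyclohexane-1,2-dicarboxylate (C3 epimers) | CC1C(=O)CC[C@@](C)(C(=O)OCC[Si](C)(C)C)[C@H]1C(=O)OCC[Si](C)(C)C | intermediate
9 | bis[2-(trimethylsilyl)ethyl] (1R,2S)-1,3-dimethyl-4-{[(trifluoromethyl)sulfonyl]oxy}cyclohex-3-ene-1,2-dicarboxylate | CC1=C(OS(=O)(=O)C(F)(F)F)CC[C@@](C)(C(=O)OCC[Si](C)(C)C)[C@H]1C(=O)OCC[Si](C)(C)C | intermediate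
10 | bis[2-(trimethylsilyl)ethyl] (1R,2S)-1,3-dimethylcyclohex-3-ene-1,2-dicarboxylate | CC1=CCC[C@@](C)(C(=O)OCC[Si](C)(C)C)[C@H]1C(=O)OCC[Si](C)(C)C | intermediate
11 | (5R)-5-{[(1R,2S,5R)-5-methyl-2-(propan-2-yl)cyclohexyl]oxy}furan-2(5H)-one | O=C1C=C[C@H](O[C@@H]2C[C@H](C)CC[C@H]2C(C)C)O1 | starting material
12 | bis[2-(trimethylsilyl)ethyl] (1R,2S,3S)-1,3-dimethyl-3-[(2R,3S)-2-{[(1R,2S,5R)-5-methyl-2-(propan-2-yl)cyclohexyl]oxy}-5-oxooxolan-3-yl]cyclohexane-1,2-dicarboxylate | O=C1C[C@H]([C@H](O[C@@H]3C[C@H](C)CC[C@H]3C(C)C)O1)[C@]2(C)CCC[C@@](C)(C(=O)OCC[Si](C)(C)C)[C@H]2C(=O)OCC[Si](C)(C)C | intermediate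
13 | bis[2-(trimethylsilyl)ethyl] (1R,2S,3S)-3-{(2S)-4-[methoxy(methyl)amino]-1,4-dioxobutan-2-yl}-1,3-dimethylcyclohexane-1,2-dicarboxylate | CON(C)C(=O)C[C@H](C=O)[C@]1(C)CCC[C@@](C)(C(=O)OCC[Si](C)(C)C)[C@H]1C(=O)OCC[Si](C)(C)C | intermediate
14 | bis[2-(trimethylsilyl)ethyl] (1R,2S,3S)-3-{(3R)-1-methoxy-5-[methoxy(methyl)amino]-5-oxopent-1-en-3-yl}-1,3-dimethylcyclohexane-1,2-dicarboxylate (E/Z mixture) | CON(C)C(=O)C[C@H](C=COC)[C@]1(C)CCC[C@@](C)(C(=O)OCC[Si](C)(C)C)[C@H]1C(=O)OCC[Si](C)(C)C | intermediate
15 | 3-chloro-2-(chloromethyl)prop-1-ene | C=C(CCl)CCl | starting material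
16 | phenol | Oc1ccccc1 | starting material
17 | {[2-(chloromethyl)prop-2-en-1-yl]oxy}benzene | C=C(CCl)COc1ccccc1 | intermediate
18 | [2-(phenoxymethyl)prop-2-en-1-yl]magnesium chloride (not isolated) | C=C(C[Mg]Cl)COc1ccccc1 | intermediate
19 | bis[2-(trimethylsilyl)ethyl] (1R,2S,3S)-3-[(3R)-1-methoxy-5-oxo-7-(phenoxymethyl)octa-1,7-dien-3-yl]-1,3-dimethylcyclohexane-1,2-dicarboxylate (E/Z mixture) | C=C(COc1ccccc1)CC(=O)C[C@H](C=COC)[C@]1(C)CCC[C@@](C)(C(=O)OCC[Si](C)(C)C)[C@H]1C(=O)OCC[Si](C)(C)C | intermediate
20 | bis[2-(trimethylsilyl)ethyl] (1R,2S,3S)-3-[(3R)-2-[(dimethylamino)methyl]-1,5-dioxo-7-(phenoxymethyl)oct-7-en-3-yl]-1,3-dimethylcyclohexane-1,2-dicarboxylate (C2 epimers of the side chain; not isolated) | C=C(COc1ccccc1)CC(=O)C[C@H](C(CN(C)C)C=O)[C@]1(C)CCC[C@@](C)(C(=O)OCC[Si](C)(C)C)[C@H]1C(=O)OCC[Si](C)(C)C | intermediate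
21 | bis[2-(trimethylsilyl)ethyl] (1R,2S,3S)-3-[(3S)-2-formyl-5-oxo-7-(phenoxymethyl)octa-1,7-dien-3-yl]-1,3-dimethylcyclohexane-1,2-dicarboxylate | C=C(COc1ccccc1)CC(=O)C[C@H](C(=C)C=O)[C@]1(C)CCC[C@@](C)(C(=O)OCC[Si](C)(C)C)[C@H]1C(=O)OCC[Si](C)(C)C | intermediate
22 | acyl-stabilised trimethylenemethane–palladium zwitterion from 21 (drawn as the sigma-allyl form, dppe on palladium not shown; not isolated) | C=C(C[Pd+])C=C([O-])C[C@H](C(=C)C=O)[C@]1(C)CCC[C@@](C)(C(=O)OCC[Si](C)(C)C)[C@H]1C(=O)OCC[Si](C)(C)C | intermediate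
23 | Michael adduct: cyclohexanone carrying the exocyclic aldehyde enolate and the allylpalladium unit (sigma-allyl form, dppe not shown; not isolated) | [O-]C=C1C[C@H](C(=C)C[Pd+])C(=O)C[C@H]1[C@]2(C)CCC[C@@](C)(C(=O)OCC[Si](C)(C)C)[C@H]2C(=O)OCC[Si](C)(C)C | intermediate
24 | bis[2-(trimethylsilyl)ethyl] (1R,2S,3S)-3-[(1R,2S,5R)-1-formyl-6-methylidene-4-oxobicyclo[3.2.1]octan-2-yl]-1,3-dimethylcyclohexane-1,2-dicarboxylate | C=C1C[C@]2(C=O)C[C@H]1C(=O)C[C@H]2[C@]1(C)CCC[C@@](C)(C(=O)OCC[Si](C)(C)C)[C@H]1C(=O)OCC[Si](C)(C)C | intermediate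
25 | (1R,2S,3S)-3-[(1R,2S,5R)-1-formyl-6-methylidene-4-oxobicyclo[3.2.1]octan-2-yl]-1,3-dimethylcyclohexane-1,2-dicarboxylic acid (CNP0320711.1) | C=C1C[C@]2(C=O)C[C@H]1C(=O)C[C@H]2[C@]1(C)CCC[C@@](C)(C(=O)O)[C@H]1C(=O)O | target

**Totals and risks**
Total step count: 14. Longest linear sequence: 12 steps (steps 1, 3 to 9, 11 to 14); steps 2 and 10 make side fragments.

1. Step 13 (proposed new method). What may go wrong: 1,2-addition of the stabilised carbanion to the aldehyde followed by O-allylation, O-allylation of the ketone enolate leading towards a furan, migration of the beta,gamma-double bond into conjugation, or oligomerisation. Fallback with known reactions, from 21 back to 24: a catalytic amount of Cs2CO3 in MeCN at 0 °C should effect only the intramolecular Michael addition and give the monocyclic keto aldehyde F1; F1 is then closed in a separate operation by a Tsuji–Trost alkylation of its alpha-branched aldehyde (Pd(PPh3)4 with catalytic pyrrolidine as enamine co-catalyst, THF, rt), which should give 24 under the same axial-attack control.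

2. Step 7. What may go wrong: premature reduction of the tertiary radical under the hydride conditions, or insufficient facial discrimination at the planar radical. Fallback, from 10 back to 12: Mukaiyama hydration (Mn(dpm)3, PhSiH3, O2, i-PrOH) to the tertiary alcohol F2; acylation with methyl chlorooxoacetate (Et3N, DMAP) to the methyl oxalate F3; half-saponification with CsOH (1 equiv, THF/water) to the caesium oxalate F4; visible-light photoredox decarboxylative Giese addition of F4 to 11 (Ir[dF(CF3)ppy]2(dtbbpy)PF6, DME/DMF, water, blue light, rt), where the aprotic medium and lower temperature should favour addition over reduction.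

3. Step 11. What may go wrong: homocoupling during formation of the functionalised allylic Grignard reagent, or base-induced migration of the new double bond into conjugation on work-up. Fallback, from 14 back to 19: reduction of the N-methoxy-N-methylamide with i-Bu2AlH (THF, −78 °C) to the aldehyde F5; Barbier allylation of F5 with 17 and indium powder (NaI, THF/water) to the homoallylic alcohol F6; oxidation of F6 with DMP (1,1,1-triacetoxy-1,1-dihydro-1,2-benziodoxol-3(1H)-one) and NaHCO3 in CH2Cl2 to 19.

**Further compounds**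
F1 | step 13 | bis[2-(trimethylsilyl)ethyl] (1R,2S,3S)-3-[2-formyl-5-oxo-4-(3-phenoxyprop-1-en-2-yl)cyclohexyl]-1,3-dimethylcyclohexane-1,2-dicarboxylate (ring C centres as in 24, formyl-bearing carbon as a mixture) | O=CC1C[C@H](C(=C)COc2ccccc2)C(=O)C[C@H]1[C@]3(C)CCC[C@@](C)(C(=O)OCC[Si](C)(C)C)[C@H]3C(=O)OCC[Si](C)(C)C
F2 | step 7 | bis[2-(trimethylsilyl)ethyl] 3-hydroxy-1,3-dimethylcyclohexane-1,2-dicarboxylate (ester-bearing centres as in 10, carbinol epimers) | CC1(O)CCC[C@@](C)(C(=O)OCC[Si](C)(C)C)[C@H]1C(=O)OCC[Si](C)(C)C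
F3 | step 7 | methyl oxalate of F2 | CC1(OC(=O)C(=O)OC)CCC[C@@](C)(C(=O)OCC[Si](C)(C)C)[C@H]1C(=O)OCC[Si](C)(C)C
F4 | step 7 | caesium oxalate of F2 | CC1(OC(=O)C(=O)[O-])CCC[C@@](C)(C(=O)OCC[Si](C)(C)C)[C@H]1C(=O)OCC[Si](C)(C)C.[Cs+]
F5 | step 11 | bis[2-(trimethylsilyl)ethyl] (1R,2S,3S)-3-[(3R)-1-methoxy-5-oxopent-1-en-3-yl]-1,3-dimethylcyclohexane-1,2-dicarboxylate | O=CC[C@H](C=COC)[C@]1(C)CCC[C@@](C)(C(=O)OCC[Si](C)(C)C)[C@H]1C(=O)OCC[Si](C)(C)C
F6 | step 11 | bis[2-(trimethylsilyl)ethyl] (1R,2S,3S)-3-[(3R)-5-hydroxy-1-methoxy-7-(phenoxymethyl)octa-1,7-dien-3-yl]-1,3-dimethylcyclohexane-1,2-dicarboxylate (carbinol epimers) | C=C(COc1ccccc1)CC(O)C[C@H](C=COC)[C@]1(C)CCC[C@@](C)(C(=O)OCC[Si](C)(C)C)[C@H]1C(=O)OCC[Si](C)(C)C
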